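The route cuts lactone B at C3'–C4' and O1'–C2'. The cis C3'/C4' pair, flanked by the phenolic O1' of ring B and the C4' aryl group, is read as the adduct of the ring B ortho-quinone methide and a ketene enolate. One alkaloid-catalysed formal [4+2] therefore joins the two halves, closes lactone B and sets both new stereocentres. Its partners are the sulfone-masked pentaoxygenated methide and the acetyl chloride of the finished, enantiopure trans lactone A, made by rhodium-catalysed aryl addition to a coumarin and anti alkylation. All eight phenols travel as benzyl ethers, removed together at the end.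

Key step: step 13

Remark: numbering follows chroman-2-one, unprimed for the 5,7-dioxygenated lactone A and primed for the 5,6,7,8-tetraoxygenated lactone B. The target has eight phenolic hydroxyls, so the protected product of the key step is an octabenzyl ether. The methide is released before the acid chloride is added, so that the free phenol of the sulfone is not acylated. The facial sense assigned to O-benzoylquinine is an expectation, not an established fact for this substrate, and is to be confirmed in the first experiment.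

Step 1
Reactants: 1 phloroglucinol; 2 ethyl propiolate
Product: 3 5,7-dihydroxycoumarin
Conditions: ZnCl2 (1 equiv), dioxane, 95 °C
Reagents that add atoms: none
Why: Pechmann-type hydroarylation–lactonisation, in which a ring carbon of the symmetric triphenol adds to the ZnCl2-activated propiolate and the (Z)-2-hydroxycinnamate lactonises with loss of ethanol, so only one coumarin can form.

Step 2
Reactants: 3 5,7-dihydroxycoumarin
Product: 4 5,7-bis(benzyloxy)coumarin
Conditions: BnBr (2.4 equiv), K2CO3, acetone, reflux
Reagents that add atoms: benzyl bromide, BrCc1ccccc1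
Why: Williamson etherification of both phenols, with the coumarin lactone stable to anhydrous carbonate.

Step 3
Reactants: 4 5,7-bis(benzyloxy)coumarin; 5 4-benzyloxyphenylboronic acid
Product: 6 (4R)-5,7-bis(benzyloxy)-4-[4-(benzyloxy)phenyl]chroman-2-one
Conditions: Rh(acac)(C2H4)2 (3 mol%), (R)-SEGPHOS (3.3 mol%), 5 (5 equiv), dioxane/H2O 10:1, 60 °C
Reagents that add atoms: none
Why: Hayashi–Miyaura asymmetric 1,4-addition, in which the aryl complex of monovalent rhodium inserts the C3=C4 bond on the face selected by (R)-SEGPHOS (the series that gives (4R)-4-arylchroman-2-ones in this reaction class) and water protonates the rhodium enolate.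

Step 4
Reactants: 6 (4R)-5,7-bis(benzyloxy)-4-[4-(benzyloxy)phenyl]chroman-2-one; 7 allyl bromoacetate
Product: 9 allyl 2-[(3S,4R)-5,7-bis(benzyloxy)-4-[4-(benzyloxy)phenyl]-2-oxochroman-3-yl]acetate (3,4-trans), via lithium enolate 8 (not isolated)
Conditions: LiN(SiMe3)2 (1.05 equiv), THF, −78 °C; then 7, −78 → −40 °C
Reagents that add atoms: none
Why: Lactone enolate alkylation (SN2 on the α-bromo ester), in which the C4 aryl group, held pseudoaxial by the peri 5-benzyloxy group, shields one face of enolate 8 so that the side chain should enter anti and give the trans (3S,4R) lactone, C4 being untouched.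

Step 5
Reactants: 9 allyl ester
Product: 10 2-[(3S,4R)-5,7-bis(benzyloxy)-4-[4-(benzyloxy)phenyl]-2-oxochroman-3-yl]acetic acid
Conditions: Pd(PPh3)4 (5 mol%), TolSO2Na (1.2 equiv), THF/H2O, rt; then 1 M HCl
Reagents that add atoms: none
Why: Tsuji–Trost deallylation, in which zerovalent palladium ionises the allyl ester to a π-allyl complex that the sulfinate captures as a sulfone under neutral conditions that spare the aryl lactone, the benzyl ethers and the C3 configuration.

Step 6
Reactants: 10 acid
Product: 11 2-[(3S,4R)-5,7-bis(benzyloxy)-4-[4-(benzyloxy)phenyl]-2-oxochroman-3-yl]acetyl chloride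
Conditions: (COCl)2 (1.5 equiv), DMF (cat.), CH2Cl2, 0 °C → rt; evaporated and used crude
Reagents that add atoms: oxalyl chloride, O=C(Cl)C(=O)Cl
Why: Acid chloride formation through the chloroiminium species from oxalyl chloride and DMF, with no Lewis acid present, so the electron-rich rings and the lactone are left alone.

Step 7
Reactants: 12 2,3,4-trihydroxybenzaldehyde
Product: 13 2,3,4-tris(benzyloxy)benzaldehyde
Conditions: BnBr (3.6 equiv), K2CO3, DMF, 60 °C
Reagents that add atoms: benzyl bromide, BrCc1ccccc1
Why: Williamson etherification of all three phenols, the warm DMF overcoming the chelated 2-hydroxyl.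

Step 8
Reactants: 13 2,3,4-tris(benzyloxy)benzaldehyde
Product: 15 2,3,4-tris(benzyloxy)phenol, via aryl formate 14 (not isolated)
Conditions: mCPBA, CH2Cl2, 0 °C → rt; then K2CO3 (cat.), MeOH, rt
Reagents that add atoms: 3-chloroperoxybenzoic acid, OOC(=O)c1cccc(Cl)c1
Why: Baeyer–Villiger (Dakin-type) oxidation, in which the electron-rich aryl group migrates in the Criegee intermediate to give formate 14, cleaved by mild methanolysis.

Step 9
Reactants: 15 2,3,4-tris(benzyloxy)phenol
Product: 16 1,2,3,4-tetrakis(benzyloxy)benzene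
Conditions: BnBr (1.2 equiv), K2CO3, DMF, rt
Reagents that add atoms: benzyl bromide, BrCc1ccccc1
Why: Williamson etherification of the single phenol, giving a symmetric tetraether whose two free positions are equivalent.

Step 10
Reactants: 16 1,2,3,4-tetrakis(benzyloxy)benzene
Product: 18 2,3,4,5-tetrakis(benzyloxy)benzaldehyde, via iminium chloride 17 (not isolated)
Conditions: POCl3, DMF, 0 → 70 °C; then ice-water
Reagents that add atoms: N,N-dimethylformamide, CN(C)C=O; water, O
Why: Vilsmeier–Haack formylation, in which the chloroiminium ion attacks one of the two equivalent free positions (each ortho and para to ether oxygens) and iminium 17 is hydrolysed on work-up, as is established for the tetramethyl analogue.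

Step 11
Reactants: 18 2,3,4,5-tetrakis(benzyloxy)benzaldehyde
Product: 20 2,3,4,5-tetrakis(benzyloxy)phenol, via aryl formate 19 (not isolated)
Conditions: mCPBA, CH2Cl2, 0 °C → rt; then K2CO3 (cat.), MeOH, rt
Reagents that add atoms: 3-chloroperoxybenzoic acid, OOC(=O)c1cccc(Cl)c1
Why: Baeyer–Villiger (Dakin-type) oxidation with migration of the aryl group, which bears ortho and para ether oxygens, followed by methanolysis of formate 19.

Step 12
Reactants: 20 2,3,4,5-tetrakis(benzyloxy)phenol; 21 4-benzyloxybenzaldehyde
Product: 22 racemic 3,4,5,6-tetrakis(benzyloxy)-2-{[4-(benzyloxy)phenyl](tosyl)methyl}phenol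
Conditions: TolSO2Na (1.5 equiv), HCO2H/H2O/THF, rt
Reagents that add atoms: sodium p-toluenesulfinate, [Na+].[O-]S(=O)c1ccc(C)cc1
Why: Three-component Friedel–Crafts (Mannich-type) sulfonylalkylation, in which the only free ring position of 20, ortho to the hydroxyl, attacks the activated aldehyde and sulfinate captures the resulting benzylic cation/quinone methide at sulfur.

Step 13
Reactants: 22 racemic sulfone; 11 acid chloride
Product: 25 (3R,4R,3'S,4'R)-octabenzyl ether of the target, via quinone methide 23 (not isolated), via ketene 24 (not isolated)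
Conditions: 22, iPr2NEt (3 equiv), CH2Cl2, rt, 30 min; then O-benzoylquinine (20 mol%), 11 (1.3 equiv in toluene, slow addition), −78 → −40 °C
Reagents that add atoms: none
Why: iPr2NEt first expels sulfinate from the phenoxide of 22 to give methide 23 and then dehydrochlorinates 11 to ketene 24, which O-benzoylquinine holds as a (Z)-acylammonium enolate; enolate carbon C3' adds to methide carbon C4' and the liberated aryloxide O1' acylates C2', releasing the alkaloid. This is the stepwise, endo-organised formal oxa-[4+2] known for cinchona-alkaloid ketene enolates with ortho-quinone-type heterodienes and for carbene-bound enolates with ortho-quinone methides, which gives cis-3,4-disubstituted dihydrocoumarins. Lactone B, the one ring formed, closes by 6-exo-trig attack of O1' on the acylammonium carbonyl once the C3'–C4' bond is made. C3' is set by the alkaloid, expected in the quinine series to leave the Si face of the enolate carbon open, and C4' by the closed transition state that pairs this face with the Re face of the methide carbon (acylammonium exo), which together should give cis (3'S,4'R). The step needs endo (cis) diastereoselectivity and catalyst control over the resident C3/C4 centres: the ring-locked s-cis oxadiene, the (Z)-enolate and the (E)-methide geometry secure the former, the E form being replenished by reversible sulfinate addition and being the only one that fits the closed transition state, while the alkaloid series is chosen for the latter. Releasing 23 before the slow addition of 11 keeps the acid chloride away from the free phenol of 22 and keeps the ketene concentration low.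

Step 14
Reactants: 25 octabenzyl ether
Product: 26 (3R,4R,3'S,4'R)-5,5',6',7,7',8'-hexahydroxy-4,4'-bis(4-hydroxyphenyl)-3,3'-bichroman-2,2'-dione (target)
Conditions: H2 (1 atm), 10% Pd/C, THF/EtOAc, rt; filtered and concentrated under argon
Reagents that add atoms: none
Why: Catalytic hydrogenolysis of the eight aryl benzyl ethers under neutral, non-nucleophilic conditions that should leave both aryl lactones and the epimerisable cis C3'/C4' pair untouched, none of the four stereocentres carrying a hydrogenolysable C–O bond.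

Compound list
1 | phloroglucinol | Oc1cc(O)cc(O)c1 | starting material
2 | ethyl propiolate | C#CC(=O)OCC | starting material
3 | 5,7-dihydroxycoumarin | O=C1C=Cc2c(O)cc(O)cc2O1 | intermediate
4 | 5,7-bis(benzyloxy)coumarin | O=C1C=Cc2c(OCc3ccccc3)cc(OCc3ccccc3)cc2O1 | intermediate
5 | 4-benzyloxyphenylboronic acid | OB(O)c1ccc(OCc2ccccc2)cc1 | starting material
6 | (4R)-5,7-bis(benzyloxy)-4-[4-(benzyloxy)phenyl]chroman-2-one | O=C1Oc2cc(OCc3ccccc3)cc(OCc3ccccc3)c2[C@@H](c2ccc(OCc3ccccc3)cc2)C1 | intermediate
7 | allyl bromoacetate | BrCC(=O)OCC=C | starting material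
8 | lithium enolate of 6 | [Li]OC1=C[C@H](c2ccc(OCc3ccccc3)cc2)c2c(OCc3ccccc3)cc(OCc3ccccc3)cc2O1 | intermediate (not isolated)
9 | allyl 2-[(3S,4R)-5,7-bis(benzyloxy)-4-[4-(benzyloxy)phenyl]-2-oxochroman-3-yl]acetate | O=C1Oc2cc(OCc3ccccc3)cc(OCc3ccccc3)c2[C@@H](c2ccc(OCc3ccccc3)cc2)[C@@H]1CC(=O)OCC=C | intermediate
10 | 2-[(3S,4R)-5,7-bis(benzyloxy)-4-[4-(benzyloxy)phenyl]-2-oxochroman-3-yl]acetic acid | O=C1Oc2cc(OCc3ccccc3)cc(OCc3ccccc3)c2[C@@H](c2ccc(OCc3ccccc3)cc2)[C@@H]1CC(=O)O | intermediate
11 | 2-[(3S,4R)-5,7-bis(benzyloxy)-4-[4-(benzyloxy)phenyl]-2-oxochroman-3-yl]acetyl chloride | O=C1Oc2cc(OCc3ccccc3)cc(OCc3ccccc3)c2[C@@H](c2ccc(OCc3ccccc3)cc2)[C@@H]1CC(=O)Cl | intermediate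
12 | 2,3,4-trihydroxybenzaldehyde | O=Cc1ccc(O)c(O)c1O | starting material
13 | 2,3,4-tris(benzyloxy)benzaldehyde | O=Cc1ccc(OCc2ccccc2)c(OCc2ccccc2)c1OCc1ccccc1 | intermediate
14 | 2,3,4-tris(benzyloxy)phenyl formate | O=COc1ccc(OCc2ccccc2)c(OCc2ccccc2)c1OCc1ccccc1 | intermediate (not isolated)
15 | 2,3,4-tris(benzyloxy)phenol | Oc1ccc(OCc2ccccc2)c(OCc2ccccc2)c1OCc1ccccc1 | intermediate
16 | 1,2,3,4-tetrakis(benzyloxy)benzene | c1cc(OCc2ccccc2)c(OCc2ccccc2)c(OCc2ccccc2)c1OCc1ccccc1 | intermediate
17 | N-[2,3,4,5-tetrakis(benzyloxy)benzylidene]-N-methylmethanaminium chloride | C[N+](C)=Cc1cc(OCc2ccccc2)c(OCc2ccccc2)c(OCc2ccccc2)c1OCc1ccccc1.[Cl-] | intermediate (not isolated)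
18 | 2,3,4,5-tetrakis(benzyloxy)benzaldehyde | O=Cc1cc(OCc2ccccc2)c(OCc2ccccc2)c(OCc2ccccc2)c1OCc1ccccc1 | intermediate
19 | 2,3,4,5-tetrakis(benzyloxy)phenyl formate | O=COc1cc(OCc2ccccc2)c(OCc2ccccc2)c(OCc2ccccc2)c1OCc1ccccc1 | intermediate (not isolated)
20 | 2,3,4,5-tetrakis(benzyloxy)phenol | Oc1cc(OCc2ccccc2)c(OCc2ccccc2)c(OCc2ccccc2)c1OCc1ccccc1 | intermediate
21 | 4-benzyloxybenzaldehyde | O=Cc1ccc(OCc2ccccc2)cc1 | starting material
22 | racemic 3,4,5,6-tetrakis(benzyloxy)-2-{[4-(benzyloxy)phenyl](tosyl)methyl}phenol | Oc1c(OCc2ccccc2)c(OCc2ccccc2)c(OCc2ccccc2)c(OCc2ccccc2)c1C(c1ccc(OCc2ccccc2)cc1)S(=O)(=O)c1ccc(C)cc1 | intermediate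
23 | (6E)-2,3,4,5-tetrakis(benzyloxy)-6-[4-(benzyloxy)benzylidene]cyclohexa-2,4-dien-1-one (ring B ortho-quinone methide) | O=C1/C(=C/c2ccc(OCc3ccccc3)cc2)C(OCc2ccccc2)=C(OCc2ccccc2)C(OCc2ccccc2)=C1OCc1ccccc1 | intermediate (not isolated)
24 | (3R,4R)-5,7-bis(benzyloxy)-4-[4-(benzyloxy)phenyl]-3-(2-oxoethenyl)chroman-2-one (ketene of 11, arrangement at C3 and C4 unchanged) | O=C1Oc2cc(OCc3ccccc3)cc(OCc3ccccc3)c2[C@@H](c2ccc(OCc3ccccc3)cc2)[C@@H]1C=C=O | intermediate (not isolated)
25 | (3R,4R)-5,7-bis(benzyloxy)-4-[4-(benzyloxy)phenyl]-3-{(3S,4R)-5,6,7,8-tetrakis(benzyloxy)-4-[4-(benzyloxy)phenyl]-2-oxochroman-3-yl}chroman-2-one (octabenzyl ether) | O=C1Oc2cc(OCc3ccccc3)cc(OCc3ccccc3)c2[C@@H](c2ccc(OCc3ccccc3)cc2)[C@@H]1[C@H]1C(=O)Oc2c(OCc3ccccc3)c(OCc3ccccc3)c(OCc3ccccc3)c(OCc3ccccc3)c2[C@H]1c1ccc(OCc2ccccc2)cc1 | intermediate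
26 | (3R,4R,3'S,4'R)-5,5',6',7,7',8'-hexahydroxy-4,4'-bis(4-hydroxyphenyl)-3,3'-bichroman-2,2'-dione | O=C1Oc2cc(O)cc(O)c2[C@@H](c2ccc(O)cc2)[C@@H]1[C@H]1C(=O)Oc2c(O)c(O)c(O)c(O)c2[C@H]1c1ccc(O)cc1 | target

Total step count: 14. Longest linear sequence: 8 steps (steps 7–12, then 13 and 14; the ring A branch, steps 1–6, then 13 and 14, is equally long).

Steps most likely to fail

Step 13. The alkaloid may not override the facial bias of the resident C3/C4 centres at C3'. Cis selectivity may also erode, through an open transition state or through base-mediated epimerisation at C3', and residual phenol may be O-acylated. A simple reversal of sense would first be met with the pseudoenantiomeric O-benzoylquinidine. The fallback proper replaces catalyst control by an auxiliary; it sets out from 11 and 22 and returns at 25. Acid chloride 11 would be N-acylated with lithiated (S)-4-benzyloxazolidin-2-one (n-BuLi, THF, −78 °C) to give the imide F1. Its chlorotitanium (Z)-enolate (TiCl4, iPr2NEt, CH2Cl2, −78 °C) would be added to methide 23, released separately from 22 with K2CO3, in a titanium enolate conjugate addition to give the phenolic Michael adduct F2. Here the benzyl group of the chelated auxiliary directs attack to the Si face of C3'; the C4' configuration would have to be verified at this stage. Et3N in CH2Cl2 would then let O1' displace the oxazolidinone and close lactone B to 25.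

Step 3. Insertion at the electron-rich, peri-substituted C4 of 4 may be slow and lose out to protodeboronation of 5. The fallback sets out from 21 and returns at 6. A Wittig reaction of 21 with (triphenylphosphoranylidene)acetaldehyde would give (E)-4-benzyloxycinnamaldehyde F3. This would be combined with commercial 3,5-bis(benzyloxy)phenol F4 under iminium catalysis ((R)-α,α-diphenylprolinol trimethylsilyl ether, benzoic acid, toluene, rt). Friedel–Crafts alkylation ortho to the hydroxyl on the Re face of the β-carbon, followed by hemiacetalisation, should give the (4R) lactol F5 as an anomeric mixture. Oxidation with TEMPO (cat.) and PhI(OAc)2 would then give lactone 6.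

Step 12. Substitution at the last, flanked ring position of 20 may be slow, and the benzylic cation may be captured by a second molecule of 20 in place of sulfinate. The fallback sets out from 20 and returns at 22. Magnesium-mediated ortho-formylation (MgCl2, Et3N, paraformaldehyde, MeCN, reflux) would give the salicylaldehyde F6. Addition of commercial 4-benzyloxyphenylmagnesium bromide (2.2 equiv, THF, 0 °C) would give the benzhydrol F7. Its benzylic hydroxyl would be exchanged for the sulfonyl group with p-toluenesulfinic acid in CH2Cl2 (SN1 substitution through the benzylic cation) to give 22.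

Further compounds
F1 | step 13 | (4S)-4-benzyl-3-{2-[(3S,4R)-5,7-bis(benzyloxy)-4-[4-(benzyloxy)phenyl]-2-oxochroman-3-yl]acetyl}oxazolidin-2-one | O=C1Oc2cc(OCc3ccccc3)cc(OCc3ccccc3)c2[C@@H](c2ccc(OCc3ccccc3)cc2)[C@@H]1CC(=O)N1[C@@H](Cc2ccccc2)COC1=O
F2 | step 13 | open-chain Michael adduct of F1 and 23, a 2-hydroxy-3,4,5,6-tetrakis(benzyloxy)phenyl compound configured at C3' and C4' as in 25 | O=C1Oc2cc(OCc3ccccc3)cc(OCc3ccccc3)c2[C@@H](c2ccc(OCc3ccccc3)cc2)[C@@H]1[C@@H](C(=O)N1[C@@H](Cc2ccccc2)COC1=O)[C@H](c1ccc(OCc2ccccc2)cc1)c1c(O)c(OCc2ccccc2)c(OCc2ccccc2)c(OCc2ccccc2)c1OCc1ccccc1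
F3 | step 3 | (E)-3-[4-(benzyloxy)phenyl]prop-2-enal | O=C/C=C/c1ccc(OCc2ccccc2)cc1
F4 | step 3 | 3,5-bis(benzyloxy)phenol | Oc1cc(OCc2ccccc2)cc(OCc2ccccc2)c1
F5 | step 3 | (4R)-5,7-bis(benzyloxy)-4-[4-(benzyloxy)phenyl]chroman-2-ol (anomeric mixture) | OC1Oc2cc(OCc3ccccc3)cc(OCc3ccccc3)c2[C@@H](c2ccc(OCc3ccccc3)cc2)C1
F6 | step 12 | 2-hydroxy-3,4,5,6-tetrakis(benzyloxy)benzaldehyde | O=Cc1c(O)c(OCc2ccccc2)c(OCc2ccccc2)c(OCc2ccccc2)c1OCc1ccccc1
F7 | step 12 | racemic 3,4,5,6-tetrakis(benzyloxy)-2-{[4-(benzyloxy)phenyl](hydroxy)methyl}phenol | OC(c1ccc(OCc2ccccc2)cc1)c1c(O)c(OCc2ccccc2)c(OCc2ccccc2)c(OCc2ccccc2)c1OCc1ccccc1
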